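All runs were computed from invented constants, noise included.

| flask | substrate | temperature | remark | time |
|---|---|---|---|---|
| violet | 0.070 M | −5 °C | run made earlier |  |
| blue | 0.28 M | 20 °C | run made earlier |  |
| south-west | 0.14 M |  | at 0 °C throughout | 2.5 min |
| south | 0.14 M |  | at 0 °C until 80 s, from then on at 40 °C | 2.5 min |

| run | time / s | target / % | substrate / % |
|---|---|---|---|
| violet | 15.0 | 0 | 99.4 |
| violet | 30.0 | 0.1 | 99.2 |
| violet | 50.0 | 0.2 | 99.2 |
| violet | 60.0 | 0.7 | 98.3 |
| violet | 80.0 | 1.3 | 99.0 |
| violet | 90.0 | 0.2 | 98.9 |
| violet | 120 | 1.7 | 98.7 |
| blue | 10.0 | 2.8 | 95.6 |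
| blue | 12.0 | 3.9 | 95.7 |
| blue | 20.0 | 9.4 | 90.4 |
| blue | 30.0 | 34.5 | 62.9 |
| blue | 40.0 | 91.4 | 0 |

(each reading ± 0.5 percentage points)

1. the flask that ends with the higher amount of target, in percent of the substrate charged, or "neither" when 2 percentage points or less lies between them (south-west / south / neither)
2. final target, as a percentage of the substrate charged, in south-west
3. final target, as a percentage of the substrate charged, in south



1. Start with the easy reading: in the blue run target climbs from 2.8% at 10.0 s to 34.5% at 30.0 s, a growth rate of 0.126 /s, and substrate reads 0% at 40.0 s, so I read a flask that idles and then finishes abruptly, target speeding its own formation.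

2. Compare two times: the take-off time (the induction period of autocatalysis), from the start until substrate is consumed at the temperature in hand, and the time the flask spends at that temperature.

3. Scale the blue run's 40.0 s, its first reading with substrate at 0%, with temperature: the violet run grows at 0.0148 /s between 60.0 s and 120 s, so the blue run reads faster by a factor of 8.49 between −5 °C and 20 °C, a rough reading, since scatter is large there and the charge differs too, 0.070 M against 0.28 M.

4. Carry that factor to 0 °C, where it gives 221 s, the take-off time at 0 °C. South-west has 2.5 min, less than that, so I expect it still idling. South spends 80 s cold, about a third of that time, then 70.0 s at 40 °C, where the take-off time scales to 7.23 s, about ten times shorter, so I expect substrate consumed and target near blue's last 91.4%.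

5. The forecast says south, with 8% (4% to 20%) in south-west and 55% (10% to 93%) in south, adding “South is therefore very uncertain”; my figure for south stands higher.

6. The flasks give 3.05% in south-west and 98.1% in south, so south ends higher.

    substrate + 2 target → 3 target (k = 3.20 /M²/s, Ea = 45.0 kJ/mol)
    substrate → target (k = 2.80 × 10⁻⁴ /s, Ea = 81.0 kJ/mol)
    target ⇌ isomer of the product (K = 0.480, k = 0.0390 /s, Ea = 75.0 kJ/mol, ΔH = −57.0 kJ/mol)
    (constants at 0 °C)

South-west, given less time than 221 s, still holds 95.6% substrate at 2.50 min, while south holds 0%. Now run south-west at 15 °C instead: the same factor shortens the take-off time to 61.4 s, less than its 2.5 min, so this neighbouring flask should finish. At 2.50 min it holds 0.24% substrate and 88.3% target.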